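**Retrosynthetic overview**
1. The last step removes three MOM ethers. Before that, the pyranone ring C is cut at C3–C4. The protected flavanone is an isomer of an achiral aldehyde, so one enantioselective intramolecular Rh-catalysed alkene hydroacylation supplies ring C, the C4 ketone, the C3 methylene and the C2 stereocentre.
2. Enabling feature: C2 carries both the ring oxygen O1 and the benzofuran-5-yl group, C3 is a bare CH2, and C4 sits on ring A ortho to O1. The C2–C3 unit can therefore be an aryl 1-arylvinyl ether, O1–C2(=C3H2)–Ar, held 1,6 to a formyl C–H. It is 1,1-disubstituted, so the acyl group must go to C3, and it has no allylic hydrogen.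
3. The vinyl ether aldehyde comes from an aryl ester (ester C=O to C=CH2 with a titanium methylidene, then aryl iodide to CHO). The ester comes from a benzofuran-5-carboxylic acid and a 2-iodophenol made from phloroglucinol.
4. The prenyl group reaches C6 of the benzofuran by aromatic Claisen transfer of a 1,1-dimethylallyl group from O7. The 7-hydroxybenzofuran-5-carboxylate comes from furan-3-carbaldehyde and diethyl succinate (Stobbe condensation, then ring closure).
5. Ring order: furan (bought), then the benzene ring of the benzofuran (step 2), then pyranone ring C (step 13). Ring A is bought.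

Key step: step 13

Assumption: the sense of induction cannot be derived with certainty for this new substrate class. The DTBM-SEGPHOS enantiomer is chosen by a test run to deliver the (2S)-product, both antipodes being equally available.

**Step 1**
Reactants: 1 furan-3-carbaldehyde; 2 diethyl succinate
Product: 3 (E)-3-(ethoxycarbonyl)-4-(furan-3-yl)but-3-enoic acid
Conditions: KOt-Bu, t-BuOH, reflux; then aq. HCl
Reagents that add atoms: none
Why: Stobbe condensation, in which the succinate enolate adds to the aldehyde, the aldolate lactonises onto the distal ester, and E1cB opening of the paraconic lactone should give the half-ester with the furyl group cis to CH2CO2H (E), the geometry needed in step 2.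

**Step 2**
Reactants: 3 (E)-3-(ethoxycarbonyl)-4-(furan-3-yl)but-3-enoic acid
Product: 5 ethyl 7-hydroxy-1-benzofuran-5-carboxylate, via ethyl 7-acetoxy-1-benzofuran-5-carboxylate 4 (not isolated)
Conditions: Ac2O, NaOAc, reflux; evaporate; then K2CO3 (cat.), EtOH, 60 °C
Reagents that add atoms: acetic anhydride, CC(=O)OC(C)=O (acetyl group of 4 only, lost again in the same step)
Why: The mixed anhydride of 3 should acylate the nucleophilic α-carbon C2 of the furan (intramolecular Friedel–Crafts acylation, the classical Stobbe benzannulation, whereas attack at C4 would give an isobenzofuran), the ketone enolises and is trapped as acetate 4, and K2CO3/EtOH then removes only the phenolic acetate by a transesterification that is degenerate at the ethyl ester.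

**Step 3**
Reactants: 6 2-methylbut-3-en-2-ol
Product: 8 tert-butyl 2-methylbut-3-en-2-yl carbonate, via lithium 2-methylbut-3-en-2-olate 7 (not isolated)
Conditions: n-BuLi, THF, −78 → 0 °C; then Boc2O, 0 °C → rt
Reagents that add atoms: n-butyllithium, [Li]CCCC (lithium of 7 only); di-tert-butyl dicarbonate, CC(C)(C)OC(=O)OC(=O)OC(C)(C)C
Why: O-Acylation of a tertiary lithium alkoxide by Boc2O is the standard access to a mixed tert-allylic carbonate.

**Step 4**
Reactants: 5 ethyl 7-hydroxy-1-benzofuran-5-carboxylate; 8 tert-butyl 2-methylbut-3-en-2-yl carbonate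
Product: 9 ethyl 7-[(2-methylbut-3-en-2-yl)oxy]-1-benzofuran-5-carboxylate
Conditions: Pd(PPh3)4 (3 mol %), THF, 0 °C
Reagents that add atoms: none
Why: Tsuji–Trost O-allylation, in which decarboxylative ionisation of 8 gives the 1,1-dimethyl-π-allylpalladium cation and tert-butoxide, the latter deprotonates 5, and at low temperature the phenoxide should attack the more substituted allyl terminus to give the kinetic branched ether.

**Step 5**
Reactants: 9 ethyl 7-[(2-methylbut-3-en-2-yl)oxy]-1-benzofuran-5-carboxylate
Product: 10 ethyl 7-hydroxy-6-(3-methylbut-2-en-1-yl)-1-benzofuran-5-carboxylate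
Conditions: N,N-diethylaniline, 150 °C, Ar
Reagents that add atoms: none
Why: Aromatic Claisen rearrangement, in which only C6 of the two positions ortho to O7 bears hydrogen (C7a is the ring-fusion carbon), so the [3,3] shift with allyl inversion should place a linear prenyl group at C6 before tautomerisation to the phenol, while the weakly basic solvent suppresses acid-induced chroman formation.

**Step 6**
Reactants: 10 ethyl 7-hydroxy-6-(3-methylbut-2-en-1-yl)-1-benzofuran-5-carboxylate
Product: 11 ethyl 7-(methoxymethoxy)-6-(3-methylbut-2-en-1-yl)-1-benzofuran-5-carboxylate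
Conditions: MOMCl, i-Pr2NEt, CH2Cl2, 0 °C → rt
Reagents that add atoms: chloromethyl methyl ether, COCCl
Why: Williamson-type O-alkylation should give an acetal protecting group that withstands the hydroxide, titanium and magnesium reagents that follow.

**Step 7**
Reactants: 11 ethyl 7-(methoxymethoxy)-6-(3-methylbut-2-en-1-yl)-1-benzofuran-5-carboxylate
Product: 12 7-(methoxymethoxy)-6-(3-methylbut-2-en-1-yl)-1-benzofuran-5-carboxylic acid
Conditions: LiOH, THF/MeOH/H2O, 55 °C; then 1 M HCl to pH 4, 0 °C
Reagents that add atoms: lithium hydroxide, [Li+].[OH-]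
Why: Saponification should proceed because the MOM ether, the prenyl group and the benzofuran are inert to hydroxide, and a brief cold acidification to pH 4 spares the MOM ether.

**Step 8**
Reactants: 13 phloroglucinol
Product: 14 3,5-bis(methoxymethoxy)phenol
Conditions: MOMCl (2 equiv), i-Pr2NEt, DMF, 0 °C → rt
Reagents that add atoms: chloromethyl methyl ether, COCCl
Why: This is a statistical double O-alkylation of three equivalent phenols, whose mono-, bis- and tris-ethers differ enough in polarity for chromatographic separation, and the unwanted fractions can be recycled.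

**Step 9**
Reactants: 14 3,5-bis(methoxymethoxy)phenol
Product: 15 2-iodo-3,5-bis(methoxymethoxy)phenol
Conditions: NIS (1.0 equiv), MeCN, −20 → 0 °C, dark
Reagents that add atoms: N-iodosuccinimide, O=C1CCC(=O)N1I
Why: In this electrophilic aromatic iodination the free OH is the strongest director, and the position ortho to it (also para to one OMOM) is less shielded than C4 between the two MOM ethers, so one equivalent of NIS should give the 2-iodide.

**Step 10**
Reactants: 12 7-(methoxymethoxy)-6-(3-methylbut-2-en-1-yl)-1-benzofuran-5-carboxylic acid; 15 2-iodo-3,5-bis(methoxymethoxy)phenol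
Product: 16 2-iodo-3,5-bis(methoxymethoxy)phenyl 7-(methoxymethoxy)-6-(3-methylbut-2-en-1-yl)-1-benzofuran-5-carboxylate
Conditions: DIC, DMAP, CH2Cl2, 0 °C → rt
Reagents that add atoms: none
Why: Steglich esterification through the acylpyridinium ion couples hindered acids with phenols under neutral conditions that leave the MOM ethers, the aryl iodide and the alkene untouched.

**Step 11**
Reactants: 16 2-iodo-3,5-bis(methoxymethoxy)phenyl 7-(methoxymethoxy)-6-(3-methylbut-2-en-1-yl)-1-benzofuran-5-carboxylate
Product: 17 5-{1-[2-iodo-3,5-bis(methoxymethoxy)phenoxy]ethenyl}-7-(methoxymethoxy)-6-(3-methylbut-2-en-1-yl)-1-benzofuran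
Conditions: Cp2TiMe2 (3 equiv), toluene, 75 °C, dark; filtration through basic alumina
Reagents that add atoms: dimethyltitanocene, [CH3-].[CH3-].[Ti+4].c1cc[cH-]c1.c1cc[cH-]c1
Why: Petasis methylenation, in which thermally formed Cp2Ti=CH2 adds [2+2] to the ester carbonyl and cycloreversion of the oxatitanacyclobutane gives the enol ether, has close precedent for aryl benzoates and is run without acid, so acetals, aryl iodide and alkenes should survive.

**Step 12**
Reactants: 17 5-{1-[2-iodo-3,5-bis(methoxymethoxy)phenoxy]ethenyl}-7-(methoxymethoxy)-6-(3-methylbut-2-en-1-yl)-1-benzofuran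
Product: 19 2-({1-[7-(methoxymethoxy)-6-(3-methylbut-2-en-1-yl)-1-benzofuran-5-yl]ethenyl}oxy)-4,6-bis(methoxymethoxy)benzaldehyde, via arylmagnesium chloride 18 (not isolated)
Conditions: i-PrMgCl·LiCl, THF, −20 → 0 °C; then DMF, → rt; pH 7 buffer
Reagents that add atoms: isopropylmagnesium chloride–lithium chloride, CC(C)[Mg]Cl.[Li+].[Cl-] (MgCl of 18 only); N,N-dimethylformamide, CN(C)C=O
Why: Iodine–magnesium exchange with the turbo-Grignard reagent is fast on an aryl iodide flanked by two oxygen substituents and, unlike an alkyllithium, should not deprotonate C2–H of the benzofuran, after which Bouveault formylation with DMF and a buffered work-up deliver the aldehyde without hydrolysing the enol ether.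

**Step 13**
Reactants: 19 2-({1-[7-(methoxymethoxy)-6-(3-methylbut-2-en-1-yl)-1-benzofuran-5-yl]ethenyl}oxy)-4,6-bis(methoxymethoxy)benzaldehyde
Product: 20 (2S)-5,7-bis(methoxymethoxy)-2-[7-(methoxymethoxy)-6-(3-methylbut-2-en-1-yl)-1-benzofuran-5-yl]-2,3-dihydro-4H-chromen-4-one
Conditions: [Rh(cod)Cl]2 (2.5 mol %), DTBM-SEGPHOS (5 mol %, of the handedness that delivers 2S), NaBArF4 (5 mol %), 4 Å MS, 1,4-dioxane, 80 °C
Reagents that add atoms: none
Why: Proposed new method: the cationic Rh(I)–diphosphine should bind the enol-ether C=C of 19, insert into the formyl C–H to give an alkene-chelated acyl–Rh(III) hydride, pass the hydride to the alkene carbon that bears O1 and the benzofuranyl group (future C2), and then join the former =CH2 carbon (C3) to the acyl carbon (C4) by reductive elimination from a seven-membered acyl–alkyl rhodacycle. The closest known reaction types are the Rh/DTBM-SEGPHOS-catalysed endo- and enantioselective hydroacylation of 2-(2-arylallyl)benzaldehydes to 3-aryl-1-tetralones (same 1,6-array, CH2 in place of O1) and that of N-(1-arylvinyl)indole-2-carbaldehydes (heteroatom on the carbon that becomes the stereocentre), whereas an aryl 1-arylvinyl ether has not been used as the acceptor. One ring is closed, the pyranone ring C, in a formal 6-endo-trig mode. The only new stereocentre, C2, is fixed in the hydride-transfer step by the C2-symmetric ligand, whose bulky aryl quadrants should distinguish the two alkene faces through the size difference between the twisted ortho-prenylated benzofuranyl group and the tether oxygen, with no substrate element taking part. The step needs regioselectivity for acyl transfer to CH2 over the five-ring 2-methylbenzofuran-3-one mode, which the 1,1-disubstitution secures because a tertiary alkyl–rhodium is avoided, and chemoselectivity over the prenyl and furan C=C bonds, which are trisubstituted or aromatic and cannot chelate the acyl–rhodium centre. Alkene isomerisation and the carbonyl–ene reaction, the side paths of the all-carbon tether, are shut off because the alkene has no allylic hydrogen, and decarbonylation should be held back by chelation through the alkene and the two ortho ether oxygens.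

**Step 14**
Reactants: 20 (2S)-5,7-bis(methoxymethoxy)-2-[7-(methoxymethoxy)-6-(3-methylbut-2-en-1-yl)-1-benzofuran-5-yl]-2,3-dihydro-4H-chromen-4-one
Product: 21 (2S)-5,7-dihydroxy-2-[7-hydroxy-6-(3-methylbut-2-en-1-yl)-1-benzofuran-5-yl]-2,3-dihydro-4H-chromen-4-one
Conditions: HCl (1.25 M in MeOH), 40 °C
Reagents that add atoms: none
Why: Acid-catalysed acetal exchange with methanol should remove all three aryl MOM ethers under conditions in common use for prenylated flavanones, and C2 should hold because opening of ring C to the chalcone is a base-driven process.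

**Compound list**
1 | furan-3-carbaldehyde | O=Cc1ccoc1 | starting material
2 | diethyl succinate | CCOC(=O)CCC(=O)OCC | starting material
3 | (E)-3-(ethoxycarbonyl)-4-(furan-3-yl)but-3-enoic acid | OC(=O)C/C(=C\c1ccoc1)C(=O)OCC | intermediate
4 | ethyl 7-acetoxy-1-benzofuran-5-carboxylate (not isolated) | CCOC(=O)c1cc(OC(C)=O)c2occc2c1 | intermediate
5 | ethyl 7-hydroxy-1-benzofuran-5-carboxylate | CCOC(=O)c1cc(O)c2occc2c1 | intermediate
6 | 2-methylbut-3-en-2-ol | CC(C)(O)C=C | starting material
7 | lithium 2-methylbut-3-en-2-olate (not isolated) | [Li+].[O-]C(C)(C)C=C | intermediate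
8 | tert-butyl 2-methylbut-3-en-2-yl carbonate | CC(C)(C)OC(=O)OC(C)(C)C=C | intermediate
9 | ethyl 7-[(2-methylbut-3-en-2-yl)oxy]-1-benzofuran-5-carboxylate | CCOC(=O)c1cc(OC(C)(C)C=C)c2occc2c1 | intermediate
10 | ethyl 7-hydroxy-6-(3-methylbut-2-en-1-yl)-1-benzofuran-5-carboxylate | CCOC(=O)c1cc2ccoc2c(O)c1CC=C(C)C | intermediate
11 | ethyl 7-(methoxymethoxy)-6-(3-methylbut-2-en-1-yl)-1-benzofuran-5-carboxylate | CCOC(=O)c1cc2ccoc2c(OCOC)c1CC=C(C)C | intermediate
12 | 7-(methoxymethoxy)-6-(3-methylbut-2-en-1-yl)-1-benzofuran-5-carboxylic acid | OC(=O)c1cc2ccoc2c(OCOC)c1CC=C(C)C | intermediate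
13 | phloroglucinol | Oc1cc(O)cc(O)c1 | starting material
14 | 3,5-bis(methoxymethoxy)phenol | COCOc1cc(O)cc(OCOC)c1 | intermediate
15 | 2-iodo-3,5-bis(methoxymethoxy)phenol | COCOc1cc(O)c(I)c(OCOC)c1 | intermediate
16 | 2-iodo-3,5-bis(methoxymethoxy)phenyl 7-(methoxymethoxy)-6-(3-methylbut-2-en-1-yl)-1-benzofuran-5-carboxylate | COCOc1cc(OC(=O)c2cc3ccoc3c(OCOC)c2CC=C(C)C)c(I)c(OCOC)c1 | intermediate
17 | 5-{1-[2-iodo-3,5-bis(methoxymethoxy)phenoxy]ethenyl}-7-(methoxymethoxy)-6-(3-methylbut-2-en-1-yl)-1-benzofuran | COCOc1cc(OC(=C)c2cc3ccoc3c(OCOC)c2CC=C(C)C)c(I)c(OCOC)c1 | intermediate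
18 | arylmagnesium chloride from 17, MgCl in place of I (not isolated) | COCOc1cc(OC(=C)c2cc3ccoc3c(OCOC)c2CC=C(C)C)c([Mg]Cl)c(OCOC)c1 | intermediate
19 | 2-({1-[7-(methoxymethoxy)-6-(3-methylbut-2-en-1-yl)-1-benzofuran-5-yl]ethenyl}oxy)-4,6-bis(methoxymethoxy)benzaldehyde | COCOc1cc(OC(=C)c2cc3ccoc3c(OCOC)c2CC=C(C)C)c(C=O)c(OCOC)c1 | intermediate
20 | (2S)-5,7-bis(methoxymethoxy)-2-[7-(methoxymethoxy)-6-(3-methylbut-2-en-1-yl)-1-benzofuran-5-yl]-2,3-dihydro-4H-chromen-4-one | CC(C)=CCc1c([C@@H]2CC(=O)c3c(OCOC)cc(OCOC)cc3O2)cc2ccoc2c1OCOC | intermediate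
21 | (2S)-5,7-dihydroxy-2-[7-hydroxy-6-(3-methylbut-2-en-1-yl)-1-benzofuran-5-yl]-2,3-dihydro-4H-chromen-4-one | CC(C)=CCc1c([C@@H]2CC(=O)c3c(O)cc(O)cc3O2)cc2ccoc2c1O | target

**Step count**
Total steps: 14. Longest linear sequence: 11 (steps 1, 2, 4, 5, 6, 7, 10, 11, 12, 13, 14).

**Steps most likely to fail**

1. **Step 13 (proposed new method).**
   - What may go wrong:
     - decarbonylation of the doubly ortho-substituted acyl–rhodium hydride;
     - β-aryloxide elimination at the alkyl–rhodium stage, which would open the ether link and erode the enantiomeric purity;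
     - slow alkene binding next to the ortho-prenyl chain;
     - poor facial selectivity.
   - The fallback uses known chemistry, forms the same C3–C4 bond, sets out from 11 and comes back at 20.
   - Chloromethyllithium (ICH2Cl, MeLi·LiBr, THF, −78 °C) should turn ester 11 into 2-chloro-1-[7-(methoxymethoxy)-6-(3-methylbut-2-en-1-yl)-1-benzofuran-5-yl]ethan-1-one F1.
   - Noyori–Ikariya transfer hydrogenation [RuCl(p-cymene)((R,R)-TsDPEN), HCO2H/Et3N] should give (1S)-2-chloro-1-[7-(methoxymethoxy)-6-(3-methylbut-2-en-1-yl)-1-benzofuran-5-yl]ethan-1-ol F2.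
   - Commercial 2,4,6-trihydroxybenzaldehyde with MOMCl (2 equiv)/i-Pr2NEt gives 2-hydroxy-4,6-bis(methoxymethoxy)benzaldehyde F3, because the hydrogen-bonded OH stays free.
   - Mitsunobu etherification of F3 with F2 (PPh3, DIAD, toluene, 0 °C) should proceed with inversion, the β-chlorine disfavouring ionisation. It gives 2-{(1R)-2-chloro-1-[7-(methoxymethoxy)-6-(3-methylbut-2-en-1-yl)-1-benzofuran-5-yl]ethoxy}-4,6-bis(methoxymethoxy)benzaldehyde F4, which has the spatial arrangement of (2S) in 20.
   - An N-heterocyclic carbene (thiazolium salt, DBU, toluene, heat) then converts the aldehyde into its Breslow intermediate. This displaces the primary chloride (6-exo-tet), a ring closure known for chroman-4-ones, to give 20.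

2. **Step 11.**
   - What may go wrong: the titanium methylidene adds slowly to a carbonyl group shielded by the ortho-prenyl chain and the ortho-iodophenoxy group, so thermal decay of the reagent outruns olefination. The enol ether may also hydrolyse on isolation.
   - The fallback changes the order of construction, so the enol ether is made while C6 is still unsubstituted and the prenyl group is delivered afterwards. It sets out from 9 and comes back at 17.
   - Saponification of 9 (LiOH) gives 7-[(2-methylbut-3-en-2-yl)oxy]-1-benzofuran-5-carboxylic acid F5.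
   - Steglich coupling of F5 with 15 gives 2-iodo-3,5-bis(methoxymethoxy)phenyl 7-[(2-methylbut-3-en-2-yl)oxy]-1-benzofuran-5-carboxylate F6.
   - The Tebbe reagent (pyridine, THF/toluene, −40 → 0 °C, too cold for a premature Claisen shift) gives 5-{1-[2-iodo-3,5-bis(methoxymethoxy)phenoxy]ethenyl}-7-[(2-methylbut-3-en-2-yl)oxy]-1-benzofuran F7.
   - Aromatic Claisen rearrangement (N,N-diethylaniline, 140 °C) gives 5-{1-[2-iodo-3,5-bis(methoxymethoxy)phenoxy]ethenyl}-6-(3-methylbut-2-en-1-yl)-1-benzofuran-7-ol F8.
   - MOMCl/i-Pr2NEt then gives 17.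

3. **Step 14.**
   - What may go wrong: acid-induced addition of the freed 7-OH to the neighbouring prenyl double bond (chroman ring formation), and loss of enantiomeric purity through reversible opening of ring C on prolonged acid treatment.
   - The fallback replaces protic solvolysis by a non-acidic exchange of protecting groups. It sets out from 20 and comes back at 21.
   - TMSOTf/2,2'-bipyridyl (MeCN, 0 °C → rt), a known conversion of aryl MOM ethers into aryl silyl ethers, should give (2S)-5,7-bis(trimethylsilyloxy)-2-[6-(3-methylbut-2-en-1-yl)-7-(trimethylsilyloxy)-1-benzofuran-5-yl]-2,3-dihydro-4H-chromen-4-one F9.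
   - Water at room temperature hydrolyses F9 to 21 under neutral conditions.

**Further compounds**
F1 | step 13 | 2-chloro-1-[7-(methoxymethoxy)-6-(3-methylbut-2-en-1-yl)-1-benzofuran-5-yl]ethan-1-one | ClCC(=O)c1cc2ccoc2c(OCOC)c1CC=C(C)C
F2 | step 13 | (1S)-2-chloro-1-[7-(methoxymethoxy)-6-(3-methylbut-2-en-1-yl)-1-benzofuran-5-yl]ethan-1-ol | CC(C)=CCc1c([C@H](O)CCl)cc2ccoc2c1OCOC
F3 | step 13 | 2-hydroxy-4,6-bis(methoxymethoxy)benzaldehyde | COCOc1cc(O)c(C=O)c(OCOC)c1
F4 | step 13 | 2-{(1R)-2-chloro-1-[7-(methoxymethoxy)-6-(3-methylbut-2-en-1-yl)-1-benzofuran-5-yl]ethoxy}-4,6-bis(methoxymethoxy)benzaldehyde | CC(C)=CCc1c([C@@H](Oc2cc(OCOC)cc(OCOC)c2C=O)CCl)cc2ccoc2c1OCOC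
F5 | step 11 | 7-[(2-methylbut-3-en-2-yl)oxy]-1-benzofuran-5-carboxylic acid | OC(=O)c1cc(OC(C)(C)C=C)c2occc2c1
F6 | step 11 | 2-iodo-3,5-bis(methoxymethoxy)phenyl 7-[(2-methylbut-3-en-2-yl)oxy]-1-benzofuran-5-carboxylate | COCOc1cc(OC(=O)c2cc(OC(C)(C)C=C)c3occc3c2)c(I)c(OCOC)c1
F7 | step 11 | 5-{1-[2-iodo-3,5-bis(methoxymethoxy)phenoxy]ethenyl}-7-[(2-methylbut-3-en-2-yl)oxy]-1-benzofuran | COCOc1cc(OC(=C)c2cc(OC(C)(C)C=C)c3occc3c2)c(I)c(OCOC)c1
F8 | step 11 | 5-{1-[2-iodo-3,5-bis(methoxymethoxy)phenoxy]ethenyl}-6-(3-methylbut-2-en-1-yl)-1-benzofuran-7-ol | COCOc1cc(OC(=C)c2cc3ccoc3c(O)c2CC=C(C)C)c(I)c(OCOC)c1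
F9 | step 14 | (2S)-5,7-bis(trimethylsilyloxy)-2-[6-(3-methylbut-2-en-1-yl)-7-(trimethylsilyloxy)-1-benzofuran-5-yl]-2,3-dihydro-4H-chromen-4-one | CC(C)=CCc1c([C@@H]2CC(=O)c3c(O[Si](C)(C)C)cc(O[Si](C)(C)C)cc3O2)cc2ccoc2c1O[Si](C)(C)C
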